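**Retrosynthetic overview** (germacrane numbering: lactone at C6/C7/C12, isovalerate at C8, acetate at C3, epoxide at C1–C10)
1. Epoxide ring last: peracid epoxidation of the 1(10)E alkene of the 4Z triene lactone, as in the late oxidase step.
2. Ten-membered carbocycle by the C6–C7 bond (the farnesyl C1–C10 bond made by the germacrene cyclase), closed on an acyclic (Z)-enal. The allyl donor is a Baylis–Hillman acetate ionised by zerovalent palladium and polarity-inverted with InI; the γ-lactone (O6–C12) closes in the same operation.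
3. Acyclic chain: C3–C4 by Ni/Cr coupling of a (Z)-iodoalkene (sets C3), C1–C2 by Negishi coupling, C7–C11 by Baylis–Hillman reaction, C10–C14 by carboalumination, C8 from (S)-epichlorohydrin.
4. Ring order: carbocycle, then lactone (same flask), then epoxide.

Assumption: in step 10 the (R)-valinol-derived Kishi ligand is taken to give the 9S carbinol; if a pilot run shows the opposite sense, its enantiomer is used.

**Step 1**
Reactants: 1 (S)-epichlorohydrin; 2 acetylene
Product: 3 (2S)-1-chloropent-4-yn-2-ol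
Conditions: n-BuLi, THF, −78 °C; BF3·OEt2, then 1, −78 °C; aq. NH4Cl
Reagents that add atoms: none
Why: Yamaguchi-type epoxide opening in which lithium acetylide attacks the BF3-activated epoxide at its unsubstituted ring carbon by SN2, so the stereocentre of 1 is untouched and becomes C8 (S) with its oxygen in place.

**Step 2**
Reactants: 3
Product: 5 (3S)-hex-1-en-5-yn-3-ol, via (2S)-2-(prop-2-yn-1-yl)oxirane 4 (not isolated)
Conditions: Me3S+ I−, n-BuLi, THF, −10 °C → rt
Reagents that add atoms: trimethylsulfonium iodide, C[S+](C)C.[I-]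
Why: Corey–Chaykovsky ylide chemistry in the Alcaraz–Mioskowski mode: the ylide closes the chlorohydrin to epoxide 4, opens it at the CH2 terminus and the betaine eliminates Me2S to the one-carbon-homologated allylic alcohol, the carbinol centre never being touched.

**Step 3**
Reactants: 5
Product: 7 (3S,5E)-6-iodo-5-methylhexa-1,5-dien-3-ol, via alkenyldimethylalane 6 (not isolated)
Conditions: AlMe3, Cp2ZrCl2 (25 mol %), CH2Cl2, 0 °C → rt; then I2, THF, −30 → 0 °C
Reagents that add atoms: trimethylaluminium, C[Al](C)C; iodine, II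
Why: Negishi zirconium-catalysed methylalumination adds CH3 and Al syn across the terminal alkyne with methyl on the internal carbon (the vinyl group and the aluminium alkoxide are spectators), and iodinolysis with retention fixes the 1(10)E alkene with its C14 methyl.

**Step 4**
Reactants: 7
Product: 8 (3S,5E)-6-iodo-5-methylhexa-1,5-dien-3-yl 3-methylbutanoate
Conditions: 3-methylbutanoyl chloride, pyridine, DMAP (cat.), CH2Cl2, 0 °C
Reagents that add atoms: 3-methylbutanoyl chloride, CC(C)CC(=O)Cl
Why: DMAP-catalysed acylation (nucleophilic acyl substitution) installs the C8 isovalerate of the target at the outset, so no protecting-group exchange is needed later.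

**Step 5**
Reactants: 8
Product: 10 (2S,4E)-5-iodo-4-methyl-1-oxopent-4-en-2-yl 3-methylbutanoate, via vicinal diol 9 (not isolated)
Conditions: OsO4 (2 mol %), NaIO4, 2,6-lutidine, dioxane–H2O 3:1, rt
Reagents that add atoms: osmium tetroxide (catalytic oxygen carrier), O=[Os](=O)(=O)=O; sodium periodate (stoichiometric oxygen source), [Na+].[O-]I(=O)(=O)=O
Why: Johnson–Lemieux oxidative cleavage (osmylation, then periodate glycol cleavage, lutidine-buffered) is selective for the monosubstituted vinyl group because the trisubstituted iodoalkene is deactivated towards OsO4, and the C8 centre is not involved.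

**Step 6**
Reactants: 10; 11 methyl acrylate
Product: 12 methyl (3RS,4S,6E)-3-hydroxy-7-iodo-6-methyl-4-[(3-methylbutanoyl)oxy]-2-methylidenehept-6-enoate
Conditions: DABCO (0.5 equiv), 11 (neat, excess), MeOH (cat.), 0 °C → rt
Reagents that add atoms: none
Why: Morita–Baylis–Hillman reaction of the highly electrophilic α-acyloxy aldehyde forms the C7–C11 bond within hours; the new carbinol centre is formed as a mixture, which does not matter because it becomes part of the π-allyl unit in step 14.

**Step 7**
Reactants: 12; 13 (1,3-dioxolan-2-ylmethyl)zinc bromide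
Product: 15 methyl (3RS,4S,6E)-3-hydroxy-6-methyl-4-[(3-methylbutanoyl)oxy]-2-methylidene-9-oxonon-6-enoate, via dioxolane acetal 14 (not isolated)
Conditions: Pd(PPh3)4 (5 mol %), THF, 40 °C; then 2 M HCl, THF, 0 °C → rt
Reagents that add atoms: water, O
Why: Negishi sp2–sp3 coupling of the alkenyl iodide (E geometry retained, free hydroxyl tolerated as zinc alkoxide) brings in C2 and C3 as a masked acetaldehyde, and acetal hydrolysis through a non-conjugated oxocarbenium ion releases the β,γ-unsaturated aldehyde.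

**Step 8**
Reactants: 16 but-2-yn-1-ol
Product: 18 (2Z)-3-iodobut-2-en-1-ol, via cyclic alkenylaluminate 17 (not isolated)
Conditions: NaAlH2(OCH2CH2OCH3)2, THF, 0 °C → rt; then I2, −78 → 0 °C
Reagents that add atoms: iodine, II
Why: Hydroxyl-directed trans-hydroalumination of the propargylic alcohol places aluminium on C3 anti to the delivered hydride, and iodinolysis with retention gives the (Z)-iodoalkene that carries the later 4Z geometry.

**Step 9**
Reactants: 18
Product: 19 tert-butyl{[(2Z)-3-iodobut-2-en-1-yl]oxy}dimethylsilane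
Conditions: TBSCl, imidazole, DMF, rt
Reagents that add atoms: tert-butyldimethylsilyl chloride, CC(C)(C)[Si](C)(C)Cl
Why: Routine silyl ether formation masks the primary allylic alcohol that will become the C6 aldehyde.

**Step 10**
Reactants: 15; 19
Product: 20 methyl (3RS,4S,6E,9S,10Z)-12-[(tert-butyldimethylsilyl)oxy]-3,9-dihydroxy-6,10-dimethyl-4-[(3-methylbutanoyl)oxy]-2-methylidenedodeca-6,10-dienoate
Conditions: 19 (3 equiv), CrCl2, NiCl2 (2 mol %), (R)-N-[2-(4-isopropyl-4,5-dihydrooxazol-2-yl)-6-methylphenyl]methanesulfonamide, Et3N, THF, rt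
Reagents that add atoms: none
Why: Asymmetric Nozaki–Hiyama–Kishi coupling (NiCl2 catalysis, CrCl2 as reductant; tolerant of the esters, acrylate and free hydroxyl) adds the alkenylchromium to the aldehyde with retention of the Z geometry, the chiral sulfonamide ligand on chromium setting the new carbinol (C3 of the target) as S, and the minor epimer is a separable diastereomer because C8 is already fixed.

**Step 11**
Reactants: 20
Product: 21 methyl (3RS,4S,6E,9S,10Z)-3,9-bis(acetyloxy)-12-[(tert-butyldimethylsilyl)oxy]-6,10-dimethyl-4-[(3-methylbutanoyl)oxy]-2-methylidenedodeca-6,10-dienoate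
Conditions: Ac2O, pyridine, DMAP (cat.), CH2Cl2, 0 °C
Reagents that add atoms: acetic anhydride, CC(=O)OC(C)=O
Why: One DMAP-catalysed acetylation esterifies both secondary hydroxyls, giving the C3 acetate of the target and turning the Baylis–Hillman alcohol into the allylic acetate that is the allyl donor of step 14 (any SN2′-isomerised primary acetate leads to the same π-allyl).

**Step 12**
Reactants: 21
Product: 22 methyl (3RS,4S,6E,9S,10Z)-3,9-bis(acetyloxy)-12-hydroxy-6,10-dimethyl-4-[(3-methylbutanoyl)oxy]-2-methylidenedodeca-6,10-dienoate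
Conditions: HF·pyridine, pyridine, THF, 0 °C
Reagents that add atoms: none
Why: Buffered fluoride desilylation removes the TBS group without touching the four esters.

**Step 13**
Reactants: 22
Product: 23 methyl (3RS,4S,6E,9S,10Z)-3,9-bis(acetyloxy)-6,10-dimethyl-4-[(3-methylbutanoyl)oxy]-2-methylidene-12-oxododeca-6,10-dienoate
Conditions: MnO2 (activated), CH2Cl2, rt, dark
Reagents that add atoms: none
Why: MnO2 oxidation is specific for the primary allylic alcohol and, being neutral and heterogeneous, preserves the Z enal geometry and avoids the acid-promoted ene cyclisation to which neral-type enals are prone.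

**Step 14**
Reactants: 23
Product: 25 (3aR,4S,6E,9S,10Z,11aR)-9-(acetyloxy)-6,10-dimethyl-3-methylidene-2-oxo-2,3,3a,4,5,8,9,11a-octahydrocyclodeca[b]furan-4-yl 3-methylbutanoate, via ring-closed hydroxy ester 24 (not isolated)
Conditions: Pd(PPh3)4 (10 mol %), InI (2 equiv), THF, 2 mM (slow addition of 23), rt; then PPTS, CH2Cl2, rt
Reagents that add atoms: none
Why: Proposed new method: zerovalent palladium ionises the doubly activated Baylis–Hillman acetate (expected to be far faster than the C3 acetate on its hindered, electron-poor alkene) to a 2-methoxycarbonyl-π-allyl complex in which the C7 configuration is erased, InI reduces this to a nucleophilic allylindium (Araki umpolung allylation; closest ring-forming precedents are the Pd/Et2Zn closure of a farnesal-derived allyl chloride to a germacrane ring and CrCl2 Nozaki–Hiyama–Kishi closures to germacranolides), which adds through C7 to the (Z)-enal in a chair-like six-centre transition state embedded in the forming ten-membered ring, with H8 eclipsing the allyl plane and the aldehyde approaching anti to the C8–O bond (expected 7R) and the enal substituent pseudo-equatorial (expected 6R, H6/H7 trans), after which mild acid closes the 6,12-lactone.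

**Step 15**
Reactants: 25
Product: 26 (1R,2S,4R,6R,8S,9Z,11R)-8-(acetyloxy)-4,9-dimethyl-14-methylidene-13-oxo-5,12-dioxatricyclo[9.3.0.0^4,6]tetradec-9-en-2-yl 3-methylbutanoate (target)
Conditions: mCPBA, NaHCO3, CH2Cl2, 0 °C
Reagents that add atoms: 3-chloroperbenzoic acid, OOC(=O)c1cccc(Cl)c1
Why: Prilezhaev epoxidation attacks only the electron-rich 1(10)E alkene (the 4Z alkene is flanked by two allylic oxygens, the methylidene is conjugated) and, by analogy with germacranolide epoxidations, from the outer face of the ring with C14 on the β face, giving the 1β,10α (1R,10R) trans-epoxide of the natural 1(10)-epoxyheliangolides.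

**Compound list**
1 | (S)-epichlorohydrin, (2S)-2-(chloromethyl)oxirane | ClC[C@@H]1CO1 | starting material
2 | acetylene | C#C | starting material
3 | (2S)-1-chloropent-4-yn-2-ol | C#CC[C@H](O)CCl | intermediate
4 | (2S)-2-(prop-2-yn-1-yl)oxirane | C#CC[C@H]1CO1 | intermediate (not isolated)
5 | (3S)-hex-1-en-5-yn-3-ol | C#CC[C@H](O)C=C | intermediate
6 | alkenyldimethylalane, [(1E,4S)-4-(dimethylalumanyloxy)-2-methylhexa-1,5-dien-1-yl]dimethylalumane | C[Al](C)/C=C(\C)C[C@H](O[Al](C)C)C=C | intermediate (not isolated)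
7 | (3S,5E)-6-iodo-5-methylhexa-1,5-dien-3-ol | I/C=C(\C)C[C@H](O)C=C | intermediate
8 | (3S,5E)-6-iodo-5-methylhexa-1,5-dien-3-yl 3-methylbutanoate | I/C=C(\C)C[C@H](OC(=O)CC(C)C)C=C | intermediate
9 | vicinal diol, (2RS,3S,5E)-1,2-dihydroxy-6-iodo-5-methylhex-5-en-3-yl 3-methylbutanoate | I/C=C(\C)C[C@H](OC(=O)CC(C)C)C(O)CO | intermediate (not isolated)
10 | (2S,4E)-5-iodo-4-methyl-1-oxopent-4-en-2-yl 3-methylbutanoate | I/C=C(\C)C[C@H](OC(=O)CC(C)C)C=O | intermediate
11 | methyl acrylate | C=CC(=O)OC | starting material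
12 | methyl (3RS,4S,6E)-3-hydroxy-7-iodo-6-methyl-4-[(3-methylbutanoyl)oxy]-2-methylidenehept-6-enoate | I/C=C(\C)C[C@H](OC(=O)CC(C)C)C(O)C(=C)C(=O)OC | intermediate
13 | (1,3-dioxolan-2-ylmethyl)zinc bromide | Br[Zn]CC1OCCO1 | starting material
14 | dioxolane acetal, methyl (3RS,4S,6E)-8-(1,3-dioxolan-2-yl)-3-hydroxy-6-methyl-4-[(3-methylbutanoyl)oxy]-2-methylideneoct-6-enoate | C1COC(O1)C/C=C(\C)C[C@H](OC(=O)CC(C)C)C(O)C(=C)C(=O)OC | intermediate (not isolated)
15 | methyl (3RS,4S,6E)-3-hydroxy-6-methyl-4-[(3-methylbutanoyl)oxy]-2-methylidene-9-oxonon-6-enoate | O=CC/C=C(\C)C[C@H](OC(=O)CC(C)C)C(O)C(=C)C(=O)OC | intermediate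
16 | but-2-yn-1-ol | CC#CCO | starting material
17 | cyclic alkenylaluminate, sodium 2,2-bis(2-methoxyethoxy)-3-methyl-2,5-dihydro-1,2-oxaaluminol-2-uide | [Na+].C/C1=C/CO[Al-]1(OCCOC)OCCOC | intermediate (not isolated)
18 | (2Z)-3-iodobut-2-en-1-ol | OC/C=C(/C)I | intermediate
19 | tert-butyl{[(2Z)-3-iodobut-2-en-1-yl]oxy}dimethylsilane | CC(C)(C)[Si](C)(C)OC/C=C(/C)I | intermediate
20 | methyl (3RS,4S,6E,9S,10Z)-12-[(tert-butyldimethylsilyl)oxy]-3,9-dihydroxy-6,10-dimethyl-4-[(3-methylbutanoyl)oxy]-2-methylidenedodeca-6,10-dienoate | CC(C)(C)[Si](C)(C)OC/C=C(/C)[C@@H](O)C/C=C(\C)C[C@H](OC(=O)CC(C)C)C(O)C(=C)C(=O)OC | intermediate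
21 | methyl (3RS,4S,6E,9S,10Z)-3,9-bis(acetyloxy)-12-[(tert-butyldimethylsilyl)oxy]-6,10-dimethyl-4-[(3-methylbutanoyl)oxy]-2-methylidenedodeca-6,10-dienoate | CC(C)(C)[Si](C)(C)OC/C=C(/C)[C@@H](OC(C)=O)C/C=C(\C)C[C@H](OC(=O)CC(C)C)C(OC(C)=O)C(=C)C(=O)OC | intermediate
22 | methyl (3RS,4S,6E,9S,10Z)-3,9-bis(acetyloxy)-12-hydroxy-6,10-dimethyl-4-[(3-methylbutanoyl)oxy]-2-methylidenedodeca-6,10-dienoate | OC/C=C(/C)[C@@H](OC(C)=O)C/C=C(\C)C[C@H](OC(=O)CC(C)C)C(OC(C)=O)C(=C)C(=O)OC | intermediate
23 | methyl (3RS,4S,6E,9S,10Z)-3,9-bis(acetyloxy)-6,10-dimethyl-4-[(3-methylbutanoyl)oxy]-2-methylidene-12-oxododeca-6,10-dienoate | O=C/C=C(/C)[C@@H](OC(C)=O)C/C=C(\C)C[C@H](OC(=O)CC(C)C)C(OC(C)=O)C(=C)C(=O)OC | intermediate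
24 | ring-closed hydroxy ester, methyl 2-[(1S,2R,3Z,5S,7E,10S)-5-(acetyloxy)-2-hydroxy-4,8-dimethyl-10-[(3-methylbutanoyl)oxy]cyclodeca-3,7-dien-1-yl]prop-2-enoate | C=C(C(=O)OC)[C@H]1[C@H](O)/C=C(/C)[C@@H](OC(C)=O)C/C=C(\C)C[C@@H]1OC(=O)CC(C)C | intermediate (not isolated)
25 | (3aR,4S,6E,9S,10Z,11aR)-9-(acetyloxy)-6,10-dimethyl-3-methylidene-2-oxo-2,3,3a,4,5,8,9,11a-octahydrocyclodeca[b]furan-4-yl 3-methylbutanoate | C=C1C(=O)O[C@@H]2/C=C(/C)[C@@H](OC(C)=O)C/C=C(\C)C[C@H](OC(=O)CC(C)C)[C@@H]12 | intermediate
26 | (1R,2S,4R,6R,8S,9Z,11R)-8-(acetyloxy)-4,9-dimethyl-14-methylidene-13-oxo-5,12-dioxatricyclo[9.3.0.0^4,6]tetradec-9-en-2-yl 3-methylbutanoate (3β-acetoxy-8α-isovaleryloxy-1β,10α-epoxy-4Z-heliangolide) | C=C1C(=O)O[C@@H]2/C=C(/C)[C@@H](OC(C)=O)C[C@H]3O[C@]3(C)C[C@H](OC(=O)CC(C)C)[C@@H]12 | target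

**Step count**
Total steps: 15. Longest linear sequence: 13 (steps 1–7 and 10–15); steps 8–9 make the iodoalkene 19 in a side branch.

**Three steps most likely to fail**

Step 14 (ring closure). The allylindium must close a ten-membered ring at high dilution, so it is long-lived. Competing paths are 1,4-elimination of the C8 carboxylate to a 2-methoxycarbonyl diene, ionisation of the C3 acetate by palladium, a neral-type ene cyclisation if the medium becomes Lewis acidic, and the wrong C6/C7 diastereomer. Fallback with a stoichiometric chromium Barbier closure of a preformed allyl bromide: it sets out from 22, which MgBr2·OEt2 in THF converts by SN2′ displacement of the Baylis–Hillman acetate into the primary allyl bromide F5. MnO2 then gives the bromo enal F6, and CrCl2 in THF/DMF at 2 mM closes it by an intramolecular Nozaki–Hiyama–Kishi reaction to 24, which lactonises with PPTS to 25, where the route is rejoined.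

Step 10 (C3 stereocentre). Ligand control on a linear β,γ-unsaturated aldehyde with a trisubstituted (Z)-alkenyl iodide may be modest, and the sense is assumed. Fallback with reagent-controlled reduction instead of stereoselective C–C bond formation: it sets out from 15, which is coupled with 19 by CrCl2/NiCl2 without ligand to give 20 together with its 9R epimer F3. MnO2 oxidises the C9 allylic alcohol of the mixture (the electron-poor Baylis–Hillman carbinol reacts much more slowly) to the enone F4, and (R)-Me-CBS oxazaborolidine with catecholborane at −40 °C reduces F4 to the 9S alcohol, which is 20.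

Step 7 (aldehyde 15). The alkylzinc may couple sluggishly beside the free hydroxyl, and the acid hydrolysis may move the C1=C10 double bond into conjugation. Fallback that reaches the aldehyde by oxidation instead of acetal hydrolysis: it sets out from 12, which undergoes Stille coupling with tributyl(vinyl)stannane (Pd(PPh3)4, DMF, rt) to the 6,8-diene F1. 9-BBN hydroborates only the terminal vinyl group of F1, and NaBO3 work-up gives the primary alcohol F2. TEMPO/PhI(OAc)2 oxidises the primary alcohol of F2 selectively to 15, where the route is rejoined.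

**Further compounds**
F1 | step 7 | methyl (3RS,4S,6E)-3-hydroxy-6-methyl-4-[(3-methylbutanoyl)oxy]-2-methylidenenona-6,8-dienoate | C=C/C=C(\C)C[C@H](OC(=O)CC(C)C)C(O)C(=C)C(=O)OC
F2 | step 7 | methyl (3RS,4S,6E)-3,9-dihydroxy-6-methyl-4-[(3-methylbutanoyl)oxy]-2-methylidenenon-6-enoate | OCC/C=C(\C)C[C@H](OC(=O)CC(C)C)C(O)C(=C)C(=O)OC
F3 | step 10 | methyl (3RS,4S,6E,9R,10Z)-12-[(tert-butyldimethylsilyl)oxy]-3,9-dihydroxy-6,10-dimethyl-4-[(3-methylbutanoyl)oxy]-2-methylidenedodeca-6,10-dienoate | CC(C)(C)[Si](C)(C)OC/C=C(/C)[C@H](O)C/C=C(\C)C[C@H](OC(=O)CC(C)C)C(O)C(=C)C(=O)OC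
F4 | step 10 | methyl (3RS,4S,6E,10Z)-12-[(tert-butyldimethylsilyl)oxy]-3-hydroxy-6,10-dimethyl-4-[(3-methylbutanoyl)oxy]-2-methylidene-9-oxododeca-6,10-dienoate | CC(C)(C)[Si](C)(C)OC/C=C(/C)C(=O)C/C=C(\C)C[C@H](OC(=O)CC(C)C)C(O)C(=C)C(=O)OC
F5 | step 14 | methyl (2Z,4S,6E,9S,10Z)-9-(acetyloxy)-2-(bromomethyl)-12-hydroxy-6,10-dimethyl-4-[(3-methylbutanoyl)oxy]dodeca-2,6,10-trienoate | OC/C=C(/C)[C@@H](OC(C)=O)C/C=C(\C)C[C@H](OC(=O)CC(C)C)/C=C(\CBr)C(=O)OC
F6 | step 14 | methyl (2Z,4S,6E,9S,10Z)-9-(acetyloxy)-2-(bromomethyl)-6,10-dimethyl-4-[(3-methylbutanoyl)oxy]-12-oxododeca-2,6,10-trienoate | O=C/C=C(/C)[C@@H](OC(C)=O)C/C=C(\C)C[C@H](OC(=O)CC(C)C)/C=C(\CBr)C(=O)OC
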